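**Retrosynthetic overview**

- Last disconnection: the C5 hydroxyl of unit B (the 5,7-dihydroxycoumarin half) is carried as an isopropyl ether and freed with BCl3; the C7 methyl ether of unit A (the 7-methoxycoumarin half) stays.
- Key disconnection: the pyranone of unit B (bonds C4–C4a and O1–C2) is cut back to a 2-aryloxy-5-isopropoxyresorcinol plus ethyl propiolate.
- Feature on which the strategy rests: in the benzene ring of unit B the ether carbon C8 and the oxygen-bearing C5 are para to each other. Without O1, C2, C3 and C4 a mirror plane runs through C8 and C5, so C4a and C6 are the same CH and the oxygens on C8a and C7 are the same hydroxyl.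
- The diaryl ether bond (C8 of unit A to oxygen) comes from copper-catalysed O-arylation of a 2,6-bis(MOM)-4-isopropoxyphenol with 8-iodo-7-methoxycoumarin; the phenol is made from phloroglucinol by mono-isopropylation, bis-MOM protection and directed metalation/borylation/oxidation.
- Ring order: both rings of unit A arrive intact with umbelliferone, the benzene ring of unit B with phloroglucinol; the pyranone of unit B is the only ring formed in the route (step 8).

Key step: step 8

Remark: the target has no stereocentre, so the only stereochemical element in the route is the Z alkene of the transient cinnamate 13; both halves carry ordinary coumarin numbering.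

**Route**

Step 1
Reactants: 1 phloroglucinol
Product: 2 5-isopropoxybenzene-1,3-diol
Conditions: 2-bromopropane (1 equiv), 1 (3 equiv), K2CO3 (1.1 equiv), DMF, 60 °C
Reagents that add atoms: 2-bromopropane CC(C)Br
Why: Williamson etherification of the phenoxide with a secondary bromide in a dipolar aprotic solvent should go at oxygen, and the excess of the symmetric triol (removed afterwards by aqueous wash) should keep di- and tri-ethers minor.

Step 2
Reactants: 2 5-isopropoxybenzene-1,3-diol
Product: 3 1-isopropoxy-3,5-bis(methoxymethoxy)benzene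
Conditions: MOMCl (2.6 equiv), i-Pr2NEt (3 equiv), CH2Cl2, 0 °C → rt
Reagents that add atoms: chloromethyl methyl ether COCCl
Why: O-alkylation of both phenols with MOMCl is standard acetal protection and installs the two groups that direct the metalation of the next step.

Step 3
Reactants: 3 1-isopropoxy-3,5-bis(methoxymethoxy)benzene
Product: 6 4-isopropoxy-2,6-bis(methoxymethoxy)phenol, via aryllithium 4 (not isolated), via dimethyl arylboronate 5 (not isolated)
Conditions: n-BuLi (1.1 equiv), THF, 0 °C; B(OMe)3, −78 °C → rt; AcOH, 30% aq H2O2, 0 °C → rt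
Reagents that add atoms: n-butyllithium [Li]CCCC (Li of 4); trimethyl borate COB(OC)OC (B(OMe)2 of 5); hydrogen peroxide OO (O of 6)
Why: Directed ortho-metalation should remove the proton between the two MOM ethers, the only CH chelated from both sides, and borylation followed by peroxide-induced 1,2-shift of the aryl group from boron to oxygen turns the C–Li bond into C–OH.

Step 4
Reactants: 7 7-hydroxycoumarin (umbelliferone)
Product: 8 7-hydroxy-8-iodocoumarin
Conditions: I2 (1.05 equiv), KI, 20% aq NH3, rt; then dilute H2SO4 to pH 3
Reagents that add atoms: iodine II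
Why: Electrophilic aromatic iodination of the phenoxide should go ortho to the oxygen at C8, the most nucleophilic ring position of 7-hydroxycoumarins (the usual site of their Mannich, Duff and Claisen chemistry).

Step 5
Reactants: 8 7-hydroxy-8-iodocoumarin
Product: 9 8-iodo-7-methoxycoumarin
Conditions: MeI (1.5 equiv), K2CO3, acetone, reflux
Reagents that add atoms: iodomethane CI
Why: Williamson methylation of the acidic 7-hydroxyl is straightforward and the lactone is inert to K2CO3 in acetone.

Step 6
Reactants: 6 4-isopropoxy-2,6-bis(methoxymethoxy)phenol; 9 8-iodo-7-methoxycoumarin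
Product: 10 8-[4-isopropoxy-2,6-bis(methoxymethoxy)phenoxy]-7-methoxycoumarin
Conditions: 6 (1.3 equiv), CuI (20 mol%), picolinic acid (40 mol%), K3PO4 (2 equiv), degassed DMSO, 90 °C, argon; aq NH4Cl work-up
Reagents that add atoms: none
Why: Ullmann-type O-arylation in which the picolinate-ligated monovalent copper phenoxide of 6 engages the C8–I bond of 9 and reductive elimination forms the C8–O bond; the electron-rich phenoxide with the electron-poorer aryl iodide is the favourable pairing, and this ligand system is the one used for ortho-substituted partners.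

Step 7
Reactants: 10 8-[4-isopropoxy-2,6-bis(methoxymethoxy)phenoxy]-7-methoxycoumarin
Product: 11 8-(2,6-dihydroxy-4-isopropoxyphenoxy)-7-methoxycoumarin
Conditions: HCl (2 M in MeOH), MeOH, 40 °C
Reagents that add atoms: none
Why: Acid-catalysed methanolysis of the two MOM acetals frees the hydroxyls while methanol carries the methoxymethyl cation away as dimethoxymethane, and the isopropyl ether, the diaryl ether and the lactone are stable to dilute methanolic HCl.

Step 8
Reactants: 11 8-(2,6-dihydroxy-4-isopropoxyphenoxy)-7-methoxycoumarin; 12 ethyl propiolate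
Product: 14 8-[(7-hydroxy-5-isopropoxy-2-oxo-2H-chromen-8-yl)oxy]-7-methoxycoumarin, via Z-cinnamate ester 13 (not isolated)
Conditions: Pd(OAc)2 (5 mol%), 12 (1.1 equiv), CF3CO2H/CH2Cl2 (4:1), 0 °C → rt
Reagents that add atoms: none
Why: Divalent palladium trifluoroacetate formed in CF3CO2H coordinates the triple bond of 12, and one of the two mirror-related ring CH carbons of 11 (ortho to one hydroxyl, para to the other, ortho to the isopropoxy group) attacks the β-carbon anti to palladium in a Friedel–Crafts-type step, after which protonolysis of the vinyl–palladium bond releases Z-cinnamate 13 with the aryl group and the ester cis. The closest known reaction type is the palladium-catalysed hydroarylation of propiolates by electron-rich phenols with lactonisation in the same flask, a Pechmann-type coumarin synthesis that works best on phloroglucinol-type rings. The pyranone closes by 6-exo-trig acyl substitution: the hydroxyl next to the new C4–C4a bond attacks the ester carbonyl and ethanol leaves, forming O1–C2. No stereocentre is formed; the Z geometry of 13 follows from the anti addition and is consumed in the lactone. Site selectivity needs no control because the two CH positions are exchanged by the mirror plane through the ether carbon and the isopropoxy carbon of the aryloxy ring, and the constitution of the lactone is secured by the isopropyl ether, which leaves a free hydroxyl on only one side of the new side chain. The benzene ring of unit A has no free hydroxyl and is deactivated by its lactone, and a second annulation at the remaining CH should be held back by the 1.1 equiv of 12 and by the lower nucleophilicity of the hydroxycoumarin once formed.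

Step 9
Reactants: 14 8-[(7-hydroxy-5-isopropoxy-2-oxo-2H-chromen-8-yl)oxy]-7-methoxycoumarin
Product: 15 8-[(5,7-dihydroxy-2-oxo-2H-chromen-8-yl)oxy]-7-methoxycoumarin
Conditions: BCl3 (5 equiv, 1 M in CH2Cl2), CH2Cl2, −78 → 0 °C; then H2O
Reagents that add atoms: none
Why: Lewis-acid dealkylation of an aryl alkyl ether: BCl3 binds the C5 ether oxygen of unit B and the secondary isopropyl group leaves as 2-chloropropane through a cation-like transition state that the methyl ether of unit A, which has no carbonyl group to chelate boron, should not reach at 0 °C or below.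

**Compound list**

1 | phloroglucinol (benzene-1,3,5-triol) | Oc1cc(O)cc(O)c1 | starting material
2 | 5-isopropoxybenzene-1,3-diol | CC(C)Oc1cc(O)cc(O)c1 | intermediate
3 | 1-isopropoxy-3,5-bis(methoxymethoxy)benzene | CC(C)Oc1cc(OCOC)cc(OCOC)c1 | intermediate
4 | [4-isopropoxy-2,6-bis(methoxymethoxy)phenyl]lithium | [Li]c1c(OCOC)cc(OC(C)C)cc1OCOC | intermediate (not isolated)
5 | dimethyl [4-isopropoxy-2,6-bis(methoxymethoxy)phenyl]boronate | COCOc1cc(OC(C)C)cc(OCOC)c1B(OC)OC | intermediate (not isolated)
6 | 4-isopropoxy-2,6-bis(methoxymethoxy)phenol | COCOc1cc(OC(C)C)cc(OCOC)c1O | intermediate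
7 | 7-hydroxycoumarin (umbelliferone) | Oc1ccc2ccc(=O)oc2c1 | starting material
8 | 7-hydroxy-8-iodocoumarin | Oc1ccc2ccc(=O)oc2c1I | intermediate
9 | 8-iodo-7-methoxycoumarin | COc1ccc2ccc(=O)oc2c1I | intermediate
10 | 8-[4-isopropoxy-2,6-bis(methoxymethoxy)phenoxy]-7-methoxycoumarin | COc1ccc2ccc(=O)oc2c1Oc1c(OCOC)cc(OC(C)C)cc1OCOC | intermediate
11 | 8-(2,6-dihydroxy-4-isopropoxyphenoxy)-7-methoxycoumarin | COc1ccc2ccc(=O)oc2c1Oc1c(O)cc(OC(C)C)cc1O | intermediate
12 | ethyl propiolate | C#CC(=O)OCC | starting material
13 | ethyl (Z)-3-{2,4-dihydroxy-6-isopropoxy-3-[(7-methoxy-2-oxo-2H-chromen-8-yl)oxy]phenyl}prop-2-enoate | CCOC(=O)/C=C\c1c(O)c(Oc2c(OC)ccc3ccc(=O)oc23)c(O)cc1OC(C)C | intermediate (not isolated)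
14 | 8-[(7-hydroxy-5-isopropoxy-2-oxo-2H-chromen-8-yl)oxy]-7-methoxycoumarin | COc1ccc2ccc(=O)oc2c1Oc1c(O)cc(OC(C)C)c2ccc(=O)oc12 | intermediate
15 | 8-[(5,7-dihydroxy-2-oxo-2H-chromen-8-yl)oxy]-7-methoxycoumarin | COc1ccc2ccc(=O)oc2c1Oc1c(O)cc(O)c2ccc(=O)oc12 | target

**Step count**

Total: 9 steps. Longest linear sequence: 7 steps (1, 2, 3, 6, 7, 8, 9).

**Steps most likely to fail**

1. Step 6 (copper-catalysed O-arylation). Both reacting centres carry two ortho oxygen substituents, so the copper cycle may stall at the engagement of the C–I bond; hydrodeiodination of 9 and oxidative degradation of the electron-rich phenoxide of 6 would then take over. The fallback sets out from 6 and comes back at 10; it makes the ether bond by nucleophilic aromatic substitution and builds the pyranone of unit A afterwards. Phenol 6 should displace fluoride from 2-fluoro-3-methoxybenzaldehyde F1 (Cs2CO3, DMSO, 100 °C), the ortho formyl group activating the C–F carbon, to give 2-[4-isopropoxy-2,6-bis(methoxymethoxy)phenoxy]-3-methoxybenzaldehyde F2. Baeyer–Villiger oxidation (mCPBA, NaHCO3, CH2Cl2) should give 2-[4-isopropoxy-2,6-bis(methoxymethoxy)phenoxy]-3-methoxyphenyl formate F3, which K2CO3 in MeOH cleaves to 2-[4-isopropoxy-2,6-bis(methoxymethoxy)phenoxy]-3-methoxyphenol F4. Magnesium-mediated ortho-formylation (MgCl2, Et3N, paraformaldehyde, MeCN, reflux) at the only free ortho position should give 2-hydroxy-3-[4-isopropoxy-2,6-bis(methoxymethoxy)phenoxy]-4-methoxybenzaldehyde F5. Wittig olefination with ethyl (triphenylphosphoranylidene)acetate in N,N-diethylaniline at reflux should give ethyl (E)-3-{2-hydroxy-3-[4-isopropoxy-2,6-bis(methoxymethoxy)phenoxy]-4-methoxyphenyl}prop-2-enoate F6, which isomerises at that temperature to the (Z)-isomer ethyl (Z)-3-{2-hydroxy-3-[4-isopropoxy-2,6-bis(methoxymethoxy)phenoxy]-4-methoxyphenyl}prop-2-enoate F7 and lactonises to 10.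

2. Step 8 (key annulation). The reaction may over-run to a second hydroarylation at the remaining CH, a free hydroxyl may add to the activated alkyne instead of carbon, or acid loss of the isopropyl group may open the way to the isomeric lactone. The fallback sets out from 11 and comes back at 14; it makes the same C4–C4a and O1–C2 bonds in two stages by formylation and olefination. Vilsmeier–Haack formylation (POCl3, DMF, MeCN, 0 °C → rt) at one of the two equivalent CH positions should give [2,4-dihydroxy-6-isopropoxy-3-(7-methoxy-2-oxo-2H-chromen-8-yloxy)benzylidene]dimethyliminium chloride F8, hydrolysed with aqueous NaOAc to 2,4-dihydroxy-6-isopropoxy-3-[(7-methoxy-2-oxo-2H-chromen-8-yl)oxy]benzaldehyde F9. Wittig olefination with ethyl (triphenylphosphoranylidene)acetate in N,N-diethylaniline at reflux should give ethyl (E)-3-{2,4-dihydroxy-6-isopropoxy-3-[(7-methoxy-2-oxo-2H-chromen-8-yl)oxy]phenyl}prop-2-enoate F10, which isomerises thermally to 13 and lactonises to 14.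

3. Step 1 (mono-isopropylation). Mono-selectivity may be poor: over-alkylation to di- and tri-ethers and C-alkylation of the ambident phloroglucinol anion would erode the mono-ether. The fallback sets out from 1 and comes back at 2; it forms the aryl C–O bond instead of the alkyl C–O bond. Phloroglucinol is heated in 2-propanol saturated with HCl gas (70 °C), where its keto tautomer adds the alcohol at a ring carbonyl and loses water to re-aromatise as the isopropyl ether. C-alkylation is not possible by this path, and each ether formed lowers the keto content of the ring, so the reaction can be stopped at the mono-ether. No compound outside the list is made (entry F0).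

**Further compounds**

F1 | step 6 | 2-fluoro-3-methoxybenzaldehyde | COc1cccc(C=O)c1F
F2 | step 6 | 2-[4-isopropoxy-2,6-bis(methoxymethoxy)phenoxy]-3-methoxybenzaldehyde | COCOc1cc(OC(C)C)cc(OCOC)c1Oc1c(OC)cccc1C=O
F3 | step 6 | 2-[4-isopropoxy-2,6-bis(methoxymethoxy)phenoxy]-3-methoxyphenyl formate | COCOc1cc(OC(C)C)cc(OCOC)c1Oc1c(OC)cccc1OC=O
F4 | step 6 | 2-[4-isopropoxy-2,6-bis(methoxymethoxy)phenoxy]-3-methoxyphenol | COCOc1cc(OC(C)C)cc(OCOC)c1Oc1c(OC)cccc1O
F5 | step 6 | 2-hydroxy-3-[4-isopropoxy-2,6-bis(methoxymethoxy)phenoxy]-4-methoxybenzaldehyde | COCOc1cc(OC(C)C)cc(OCOC)c1Oc1c(OC)ccc(C=O)c1O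
F6 | step 6 | ethyl (E)-3-{2-hydroxy-3-[4-isopropoxy-2,6-bis(methoxymethoxy)phenoxy]-4-methoxyphenyl}prop-2-enoate | CCOC(=O)/C=C/c1ccc(OC)c(Oc2c(OCOC)cc(OC(C)C)cc2OCOC)c1O
F7 | step 6 | ethyl (Z)-3-{2-hydroxy-3-[4-isopropoxy-2,6-bis(methoxymethoxy)phenoxy]-4-methoxyphenyl}prop-2-enoate | CCOC(=O)/C=C\c1ccc(OC)c(Oc2c(OCOC)cc(OC(C)C)cc2OCOC)c1O
F8 | step 8 | [2,4-dihydroxy-6-isopropoxy-3-(7-methoxy-2-oxo-2H-chromen-8-yloxy)benzylidene]dimethyliminium chloride | C[N+](C)=Cc1c(O)c(Oc2c(OC)ccc3ccc(=O)oc23)c(O)cc1OC(C)C.[Cl-]
F9 | step 8 | 2,4-dihydroxy-6-isopropoxy-3-[(7-methoxy-2-oxo-2H-chromen-8-yl)oxy]benzaldehyde | O=Cc1c(O)c(Oc2c(OC)ccc3ccc(=O)oc23)c(O)cc1OC(C)C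
F10 | step 8 | ethyl (E)-3-{2,4-dihydroxy-6-isopropoxy-3-[(7-methoxy-2-oxo-2H-chromen-8-yl)oxy]phenyl}prop-2-enoate | CCOC(=O)/C=C/c1c(O)c(Oc2c(OC)ccc3ccc(=O)oc23)c(O)cc1OC(C)C
F0 | step 1 | none | none
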